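## Analysis of the target

Target 24 is a 3,4-dibenzyl-γ-butyrolactone (oxolan-2-one with O1, carbonyl C2, C3, C4 and C5). C3 carries ring A (2′,4′-dihydroxy-3′-methoxyphenyl) through the benzylic carbon C7′, and C4 carries ring B (4″-hydroxy-3″-methoxyphenyl) through C7″. Both stereocentres are R, which places the two benzyl arms trans on the ring. C3 lies α to the carbonyl, so it can be equilibrated, and trans is the more stable arrangement. C4 has no acidifying neighbour and must be set as one enantiomer by the synthesis itself. The sensitive groups are three free phenols (ring A is an electron-rich, contiguously substituted arene), the epimerisable C3, and the lactone carbonyl, which the 2′-hydroxyl can reach through a six-membered transition state under base. The difficulty is that the two aryl groups differ, so C2 and C5 are not interchangeable: the carbonyl must sit next to the ring A arm. The strategy rests on C4 being a CH bonded to C7″ (the CH2 of ring B), to C3 and to the one-carbon oxygenated arm C5. This is the R–CH(X)–CH2–aryl pattern that arises when a carbon nucleophile and an aryl electrophile are added across a vinylboron unit, with boron as a placeholder for C5.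

## Retrosynthetic reasoning

Lactone numbering (C2–C5, C7′, C7″) is used for all intermediates.

**24 to 23.** The three phenols are traced back to benzyl ethers. These tolerate organolithium, palladium and boron chemistry and fall together in one neutral operation. Deprotection is placed last so that the free 2′-hydroxyl never meets base in the presence of the lactone.

**23 to 22.** No bond is cut; the requirement at C3 is relaxed. Because the trans lactone is the thermodynamic isomer and only C3 is acidic, the lactone may be carried as a C3 epimer mixture 22 and corrected by equilibration. The step that creates C3 then needs no stereocontrol.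

**22 to 20 (through 21).** The O1–C2 bond is cut to a γ-hydroxy acid whose C5 oxygen is held as a silyl ether in 20. This keeps C2 and C5 distinct, so the carbonyl ends up beside the ring A arm and not beside C4.

**20 to 19 to 17.** The C2 acid is traced to a primary alcohol and this to the terminal carbon of a 1,1-disubstituted alkene. The forward reaction is an anti-Markovnikov hydroboration that puts oxygen on C2 and hydrogen on C3.

**17 to 16 to 14 (through 15).** The C4–C5 bond is cut. In the forward sense a C–B bond at C4 is extended by one carbon with retention and then oxidised. This leads to the secondary allylic boronate 14, in which boron marks the place of C5.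

**14 to 6, 10 and 11 (through 12 and 13).** The C3–C4 and C7″–aryl bonds are cut together. Both radiate from the two carbons of the vinyl group of 11, which become C4 and C7″. Ring A arrives as the alkenyl nucleophile 12 made from vinyl bromide 6, and ring B as aryl triflate 10. The forward reaction must unite three components, decide which alkenyl group on boron migrates, and set C4 by a chiral catalyst. The cut is made here because it joins both halves and creates the only stereocentre that cannot be corrected later, in one step.

**6 to 3 and 4 (through 5), then 3 to 2 to 1.** The aryl–C7′ bond is cut to an aryl Grignard reagent 5 and the allylic bromide of 4. The aryl bromide 3 comes from regioselective bromination of the dibenzyl ether 2 of commercial 1. Ring A is bought with its oxygen pattern in place.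

**10 to 9 to 7 (through 8).** The triflate comes from phenol 9, which comes from commercial aldehyde 7 by oxidative aryl migration and cleavage of the formate 8.

## Alternatives that were turned down

**Alternative 1:** Here the aryl C1′–C7′ bond is cut, and the lactone carbonyl serves as a temporary tether to the 2′-oxygen.
- Forward key step: the hydroxymethylene lactone A1 is condensed under acid with 2-methoxyresorcinol A2 (the same substance as 1) in a Pechmann reaction. The arene attacks the formyl carbon, the neighbouring phenol is acylated by C2, the butyrolactone opens, and coumarin A3 results. Reduction of the coumarin double bond, acyl transfer back to the C5 hydroxyl and removal of the tosyl group would finish the synthesis.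
- For it: it is convergent, ring A needs no protection and no organometallic reagent, the tether enforces the ring A regiochemistry, and the return from aryl ester to alkyl lactone is downhill. On convergence and protecting-group economy it is stronger than the chosen route.
- Against it: Pechmann condensations of formyl esters (as opposed to keto esters) are capricious. The acidic medium also exposes the freed primary alcohol of A3 to conjugate addition onto the coumarin. C4 must already be present as one enantiomer in A1, so the stereochemical problem is only moved to an earlier, separate asymmetric step. The final detosylation needs nucleophilic or basic conditions with the 2′-phenol free.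
- Comparison: the chosen strategy sets C4 by catalyst control in the same step that unites the two halves, and every operation has a close model.

**Alternative 2:** Here the C2–C3 and O1–C2 bonds are cut, and C2 comes from carbon dioxide A5.
- Forward key step: styrene A4 is reduced at a cathode under A5 with a proton donor. The β-carbon (C3) is carboxylated, the benzylic carbon C7′ is protonated, and the γ-hydroxy acid closes to lactone A6, which is identical with 23.
- For it: one step replaces four of the chosen route (silylation, hydroboration, oxidation, lactonisation). The lack of control at C3 is harmless because C3 is equilibrated anyway. On step economy in the end game it is clearly superior.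
- Against it: A4 is a β-alkylated trialkoxystyrene and therefore hard to reduce. At the potential required, benzyl aryl ethers may be cleaved and A5 may be reduced directly. Carboxylation must occur at a secondary carbon next to the branched C4, while benzylic carboxylation, dicarboxylation or plain alkene reduction (with the free hydroxyl as internal proton source) give wrong products. A4 still needs its own asymmetric synthesis.
- Comparison: the chosen route is longer after the stereocentre is set, but each of its operations is regiochemically unambiguous.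

**Alternative 3:** Here ring A is built, not bought: the C1′–C6′ and C2′–C3′ bonds are cut.
- Forward key step: malonate A7 adds to enone A8 (1-methoxybut-3-en-2-one) in a Michael reaction. The methoxy-bearing ketone enolate then attacks one malonate ester (Claisen closure) to give cyclohexanedione A9. Loss of the remaining ester and dehydrogenation would give the resorcinol.
- For it: the trans relation of C3 and C4 is fixed early and kinetically by alkylation of a β-benzyl lactone enolate. This is stronger than the thermodynamic correction used in the chosen route. The oxygen pattern of ring A is written by the acyclic pieces, so no aromatic substitution regiochemistry arises.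
- Against it: ring A is commercially available as 1, and building it costs at least four steps. The quaternary C1′ ester must be removed before aromatisation. In the Claisen closure the enolate can also attack the lactone carbonyl, and retro-Michael cleavage is possible. A8 polymerises readily. Dehydrogenation next to benzyl ethers and an enolisable lactone is harsh.
- Comparison: the chosen strategy is far shorter and spends its effort on the one stereocentre that cannot be corrected.

Key step: step 6

Assumption: the (Sp,Sp) enantiomer of the ligand is taken to give the R configuration at C4 in step 6, by analogy with other migrating groups of this reaction class; if the first run shows the opposite sense, the mirror-image ligand is used and nothing else changes.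

## Route

Step 1
Reactants: 1 2-methoxyresorcinol (2-methoxybenzene-1,3-diol)
Product: 2 1,3-bis(benzyloxy)-2-methoxybenzene
Conditions: BnBr (2.2 equiv), K2CO3, DMF, 60 °C
Reagents that add atoms: benzyl bromide, BrCc1ccccc1
Why: Williamson ether synthesis on both phenols; benzyl is chosen because all phenol protecting groups of the route can then be removed together by hydrogenolysis.

Step 2
Reactants: 2 1,3-bis(benzyloxy)-2-methoxybenzene
Product: 3 1,3-bis(benzyloxy)-4-bromo-2-methoxybenzene
Conditions: NBS (1.0 equiv), MeCN, 0 °C to rt
Reagents that add atoms: N-bromosuccinimide, O=C1CCC(=O)N1Br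
Why: Electrophilic aromatic bromination; C4 (equivalent to C6) is para to one benzyloxy group and ortho to the other, whereas C5 is only para to the methoxy group that its two neighbours twist out of conjugation, and one equivalent of reagent at low temperature should stop at monobromination.

Step 3
Reactants: 3 1,3-bis(benzyloxy)-4-bromo-2-methoxybenzene; 4 2,3-dibromopropene
Product: 6 1,3-bis(benzyloxy)-4-(2-bromoprop-2-en-1-yl)-2-methoxybenzene, via arylmagnesium bromide 5 (not isolated)
Conditions: Mg turnings (I2 cat.), THF, 50 °C; then 4, CuBr·SMe2 (5 mol %), THF, −20 °C to rt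
Reagents that add atoms: none
Why: Magnesium insertion gives the aryl Grignard reagent 5, and copper-catalysed allylic substitution on 4 forms the aryl–C7′ bond (SN2 and SN2′ attack give the same product); the vinylic C–Br bond is inert under these conditions and is kept for step 6.

Step 4
Reactants: 7 O-benzylvanillin (4-(benzyloxy)-3-methoxybenzaldehyde)
Product: 9 4-(benzyloxy)-3-methoxyphenol, via aryl formate 8 (not isolated)
Conditions: mCPBA, CH2Cl2, rt; aq NaHCO3 wash; then K2CO3 (cat.), MeOH, rt
Reagents that add atoms: meta-chloroperoxybenzoic acid, OOC(=O)c1cccc(Cl)c1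
Why: Baeyer–Villiger oxidation (Dakin-type): the electron-rich aryl group migrates to oxygen in the Criegee intermediate to give formate 8, which methanolysis cleaves to the phenol.

Step 5
Reactants: 9 4-(benzyloxy)-3-methoxyphenol
Product: 10 4-(benzyloxy)-3-methoxyphenyl trifluoromethanesulfonate
Conditions: Tf2O, pyridine, CH2Cl2, 0 °C
Reagents that add atoms: trifluoromethanesulfonic anhydride, O=S(=O)(OS(=O)(=O)C(F)(F)F)C(F)(F)F
Why: O-Sulfonylation of the phenol; the triflate is the electrophile of choice for step 6 because oxidative addition gives a cationic, halide-free arylpalladium species.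

Step 6
Reactants: 6 1,3-bis(benzyloxy)-4-(2-bromoprop-2-en-1-yl)-2-methoxybenzene; 11 vinylboronic acid pinacol ester; 10 4-(benzyloxy)-3-methoxyphenyl trifluoromethanesulfonate
Product: 14 2-[(2R)-1-[4-(benzyloxy)-3-methoxyphenyl]-3-[2,4-bis(benzyloxy)-3-methoxybenzyl]but-3-en-2-yl]-4,4,5,5-tetramethyl-1,3,2-dioxaborolane, via alkenyllithium 12 (not isolated), via lithium bis(alkenyl)boronate 13 (not isolated)
Conditions: t-BuLi (2.0 equiv), Et2O, −78 °C; then 11, −78 °C to rt; evaporate, THF; then 10, Pd(OAc)2 (2 mol %), (Sp,Sp)-MandyPhos ligand (Sp,Sp)-1,1′-bis[bis(3,5-dimethylphenyl)phosphino]-2,2′-bis[(R)-(dimethylamino)(phenyl)methyl]ferrocene (2.4 mol %), KOTf (2 equiv), 60 °C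
Reagents that add atoms: none
Why: Bromine–lithium exchange gives alkenyllithium 12, which adds to the boron of 11 to form the four-coordinate bis(alkenyl)boronate 13. Oxidative addition of 10 to zerovalent palladium (formed from Pd(OAc)2 and the bisphosphine) gives a cationic arylpalladium complex that binds the unsubstituted vinyl group of 13. This triggers a 1,2-metallate shift: the 2-substituted alkenyl group moves from boron to the boron-bearing vinyl carbon, anti to palladium, forming C3–C4, while the terminal carbon becomes bonded to palladium; reductive elimination then forms the C7″–aryl bond and returns zerovalent palladium. The closest known reaction type is the palladium-catalysed enantioselective conjunctive cross-coupling of bis(alkenyl)boronate complexes with aryl triflates. No ring is closed. The new stereocentre C4 is set by the chiral bisphosphine, which decides which face of the vinyl group palladium activates; the substrate is achiral, so this is pure catalyst control. The step needs the vinyl group to be the acceptor and the 1,1-disubstituted alkenyl group to migrate; this is secured because palladium prefers the less hindered alkene and the reverse role would require forming a quaternary carbon. It also needs the metallate shift to outrun direct alkenyl transfer from boron to palladium; the wide-bite-angle ligand and the non-coordinating triflate counter-ion favour this, and KOTf removes the bromide left by the exchange.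

Step 7
Reactants: 14 2-[(2R)-1-[4-(benzyloxy)-3-methoxyphenyl]-3-[2,4-bis(benzyloxy)-3-methoxybenzyl]but-3-en-2-yl]-4,4,5,5-tetramethyl-1,3,2-dioxaborolane
Product: 16 (2R)-2-[4-(benzyloxy)-3-methoxybenzyl]-3-[2,4-bis(benzyloxy)-3-methoxybenzyl]but-3-en-1-ol, via homologated boronate 15 (not isolated)
Conditions: BrCH2Cl, n-BuLi, THF, −78 °C to rt; then NaOH (aq), H2O2, 0 °C to rt
Reagents that add atoms: bromochloromethane, ClCBr; hydrogen peroxide, OO
Why: Matteson homologation: chloromethyllithium made in the flask adds to boron, and C4 migrates from boron to the CH2 carbon with retention as chloride leaves, which attaches C5 without touching the configuration; alkaline peroxide then oxidises the primary C–B bond of 15 and leaves the unactivated alkene alone.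

Step 8
Reactants: 16 (2R)-2-[4-(benzyloxy)-3-methoxybenzyl]-3-[2,4-bis(benzyloxy)-3-methoxybenzyl]but-3-en-1-ol
Product: 17 {[(2R)-2-[4-(benzyloxy)-3-methoxybenzyl]-3-[2,4-bis(benzyloxy)-3-methoxybenzyl]but-3-en-1-yl]oxy}(tert-butyl)dimethylsilane
Conditions: TBSCl, imidazole, DMF, rt
Reagents that add atoms: tert-butyldimethylsilyl chloride, CC(C)(C)[Si](C)(C)Cl
Why: Imidazole-promoted silylation of the primary alcohol; the silyl ether marks C5 as the future alkoxy carbon of the lactone, so that only the carbon oxygenated in step 9 is raised to the acid level.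

Step 9
Reactants: 17 {[(2R)-2-[4-(benzyloxy)-3-methoxybenzyl]-3-[2,4-bis(benzyloxy)-3-methoxybenzyl]but-3-en-1-yl]oxy}(tert-butyl)dimethylsilane
Product: 19 (3R)-3-[4-(benzyloxy)-3-methoxybenzyl]-2-[2,4-bis(benzyloxy)-3-methoxybenzyl]-4-[(tert-butyldimethylsilyl)oxy]butan-1-ol (mixture of epimers at C2 of the butanol, the future lactone C3), via alkylborane 18 (not isolated)
Conditions: 9-BBN, THF, 0 to 50 °C; then NaOH (aq), H2O2, 0 °C to rt
Reagents that add atoms: hydrogen peroxide, OO
Why: Hydroboration–oxidation: boron adds to the terminal carbon of the 1,1-disubstituted alkene (anti-Markovnikov) and hydrogen to the future C3, and oxidation with retention gives the primary alcohol at the future C2; the configuration created at C3 is not controlled and need not be, since step 12 corrects it.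

Step 10
Reactants: 19 (3R)-3-[4-(benzyloxy)-3-methoxybenzyl]-2-[2,4-bis(benzyloxy)-3-methoxybenzyl]-4-[(tert-butyldimethylsilyl)oxy]butan-1-ol
Product: 20 (3R)-3-[4-(benzyloxy)-3-methoxybenzyl]-2-[2,4-bis(benzyloxy)-3-methoxybenzyl]-4-[(tert-butyldimethylsilyl)oxy]butanoic acid (mixture of epimers at C2)
Conditions: TEMPO (20 mol %), PhI(OAc)2 (2.2 equiv), MeCN/pH 7 phosphate buffer (1:1), rt
Reagents that add atoms: water, O
Why: Oxoammonium (TEMPO) oxidation with PhI(OAc)2 as terminal oxidant: the primary alcohol goes to the aldehyde, whose hydrate is oxidised on to the carboxylic acid; silyl and benzyl ethers are expected to survive the buffered medium.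

Step 11
Reactants: 20 (3R)-3-[4-(benzyloxy)-3-methoxybenzyl]-2-[2,4-bis(benzyloxy)-3-methoxybenzyl]-4-[(tert-butyldimethylsilyl)oxy]butanoic acid
Product: 22 (4R)-4-[4-(benzyloxy)-3-methoxybenzyl]-3-[2,4-bis(benzyloxy)-3-methoxybenzyl]oxolan-2-one (mixture of epimers at C3), via hydroxy acid 21 (not isolated)
Conditions: HCl (2 M aq), THF, rt to 40 °C
Reagents that add atoms: none
Why: Acidic cleavage of the silyl ether frees the C5 hydroxyl of 21, which closes the five-membered lactone on the C2 acid (5-exo-trig lactonisation, O1–C2 bond); benzyl ethers are stable to dilute acid.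

Step 12
Reactants: 22 (4R)-4-[4-(benzyloxy)-3-methoxybenzyl]-3-[2,4-bis(benzyloxy)-3-methoxybenzyl]oxolan-2-one (C3 epimers)
Product: 23 (3R,4R)-3-[2,4-bis(benzyloxy)-3-methoxybenzyl]-4-[4-(benzyloxy)-3-methoxybenzyl]oxolan-2-one
Conditions: DBU (0.5 equiv), toluene, 80 °C
Reagents that add atoms: none
Why: Base-mediated epimerisation through the lactone enolate: only C3 carries an acidic hydrogen, and the trans arrangement of the two benzyl arms is the thermodynamically preferred one in 3,4-dibenzylbutyrolactones, so the mixture should converge on the 3R,4R isomer while C4 stays untouched.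

Step 13
Reactants: 23 (3R,4R)-3-[2,4-bis(benzyloxy)-3-methoxybenzyl]-4-[4-(benzyloxy)-3-methoxybenzyl]oxolan-2-one
Product: 24 (3R,4R)-3-(2,4-dihydroxy-3-methoxybenzyl)-4-(4-hydroxy-3-methoxybenzyl)oxolan-2-one (CNP0352334.1)
Conditions: H2 (1 atm), palladium on carbon (10 %), EtOAc/EtOH, rt
Reagents that add atoms: none
Why: Catalytic hydrogenolysis of the three benzyl aryl ethers under neutral conditions, which avoids enolisation at C3 and base-induced acyl transfer of the lactone carbonyl to the freed 2′-hydroxyl.

## Compound list

1 | 2-methoxyresorcinol (2-methoxybenzene-1,3-diol) | COc1c(O)cccc1O | starting material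
2 | 1,3-bis(benzyloxy)-2-methoxybenzene | COc1c(OCc2ccccc2)cccc1OCc1ccccc1 | intermediate
3 | 1,3-bis(benzyloxy)-4-bromo-2-methoxybenzene | COc1c(OCc2ccccc2)ccc(Br)c1OCc1ccccc1 | intermediate
4 | 2,3-dibromopropene | C=C(Br)CBr | starting material
5 | [2,4-bis(benzyloxy)-3-methoxyphenyl]magnesium bromide | COc1c(OCc2ccccc2)ccc([Mg]Br)c1OCc1ccccc1 | intermediate (not isolated)
6 | 1,3-bis(benzyloxy)-4-(2-bromoprop-2-en-1-yl)-2-methoxybenzene | C=C(Br)Cc1ccc(OCc2ccccc2)c(OC)c1OCc1ccccc1 | intermediate
7 | O-benzylvanillin (4-(benzyloxy)-3-methoxybenzaldehyde) | COc1cc(C=O)ccc1OCc1ccccc1 | starting material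
8 | 4-(benzyloxy)-3-methoxyphenyl formate | COc1cc(OC=O)ccc1OCc1ccccc1 | intermediate (not isolated)
9 | 4-(benzyloxy)-3-methoxyphenol | COc1cc(O)ccc1OCc1ccccc1 | intermediate
10 | 4-(benzyloxy)-3-methoxyphenyl trifluoromethanesulfonate | COc1cc(OS(=O)(=O)C(F)(F)F)ccc1OCc1ccccc1 | intermediate
11 | vinylboronic acid pinacol ester (2-ethenyl-4,4,5,5-tetramethyl-1,3,2-dioxaborolane) | C=CB1OC(C)(C)C(C)(C)O1 | starting material
12 | {3-[2,4-bis(benzyloxy)-3-methoxyphenyl]prop-1-en-2-yl}lithium | [Li]C(=C)Cc1ccc(OCc2ccccc2)c(OC)c1OCc1ccccc1 | intermediate (not isolated)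
13 | lithium {3-[2,4-bis(benzyloxy)-3-methoxyphenyl]prop-1-en-2-yl}(ethenyl)(pinacolato)borate | [Li+].C=C[B-]1(OC(C)(C)C(C)(C)O1)C(=C)Cc1ccc(OCc2ccccc2)c(OC)c1OCc1ccccc1 | intermediate (not isolated)
14 | 2-[(2R)-1-[4-(benzyloxy)-3-methoxyphenyl]-3-[2,4-bis(benzyloxy)-3-methoxybenzyl]but-3-en-2-yl]-4,4,5,5-tetramethyl-1,3,2-dioxaborolane | C=C(Cc1ccc(OCc2ccccc2)c(OC)c1OCc1ccccc1)[C@H](B1OC(C)(C)C(C)(C)O1)Cc1ccc(OCc2ccccc2)c(OC)c1 | intermediate
15 | 2-{(2R)-2-[4-(benzyloxy)-3-methoxybenzyl]-3-[2,4-bis(benzyloxy)-3-methoxybenzyl]but-3-en-1-yl}-4,4,5,5-tetramethyl-1,3,2-dioxaborolane | C=C(Cc1ccc(OCc2ccccc2)c(OC)c1OCc1ccccc1)[C@H](CB1OC(C)(C)C(C)(C)O1)Cc1ccc(OCc2ccccc2)c(OC)c1 | intermediate (not isolated)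
16 | (2R)-2-[4-(benzyloxy)-3-methoxybenzyl]-3-[2,4-bis(benzyloxy)-3-methoxybenzyl]but-3-en-1-ol | C=C(Cc1ccc(OCc2ccccc2)c(OC)c1OCc1ccccc1)[C@H](CO)Cc1ccc(OCc2ccccc2)c(OC)c1 | intermediate
17 | {[(2R)-2-[4-(benzyloxy)-3-methoxybenzyl]-3-[2,4-bis(benzyloxy)-3-methoxybenzyl]but-3-en-1-yl]oxy}(tert-butyl)dimethylsilane | C=C(Cc1ccc(OCc2ccccc2)c(OC)c1OCc1ccccc1)[C@H](CO[Si](C)(C)C(C)(C)C)Cc1ccc(OCc2ccccc2)c(OC)c1 | intermediate
18 | 9-{(3R)-3-[4-(benzyloxy)-3-methoxybenzyl]-2-[2,4-bis(benzyloxy)-3-methoxybenzyl]-4-[(tert-butyldimethylsilyl)oxy]butyl}-9-borabicyclo[3.3.1]nonane (C2 epimers) | C(B1C2CCCC1CCC2)C(Cc1ccc(OCc2ccccc2)c(OC)c1OCc1ccccc1)[C@H](CO[Si](C)(C)C(C)(C)C)Cc1ccc(OCc2ccccc2)c(OC)c1 | intermediate (not isolated)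
19 | (3R)-3-[4-(benzyloxy)-3-methoxybenzyl]-2-[2,4-bis(benzyloxy)-3-methoxybenzyl]-4-[(tert-butyldimethylsilyl)oxy]butan-1-ol (C2 epimers) | OCC(Cc1ccc(OCc2ccccc2)c(OC)c1OCc1ccccc1)[C@H](CO[Si](C)(C)C(C)(C)C)Cc1ccc(OCc2ccccc2)c(OC)c1 | intermediate
20 | (3R)-3-[4-(benzyloxy)-3-methoxybenzyl]-2-[2,4-bis(benzyloxy)-3-methoxybenzyl]-4-[(tert-butyldimethylsilyl)oxy]butanoic acid (C2 epimers) | OC(=O)C(Cc1ccc(OCc2ccccc2)c(OC)c1OCc1ccccc1)[C@H](CO[Si](C)(C)C(C)(C)C)Cc1ccc(OCc2ccccc2)c(OC)c1 | intermediate
21 | (3R)-3-[4-(benzyloxy)-3-methoxybenzyl]-2-[2,4-bis(benzyloxy)-3-methoxybenzyl]-4-hydroxybutanoic acid (C2 epimers) | OC(=O)C(Cc1ccc(OCc2ccccc2)c(OC)c1OCc1ccccc1)[C@H](CO)Cc1ccc(OCc2ccccc2)c(OC)c1 | intermediate (not isolated)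
22 | (4R)-4-[4-(benzyloxy)-3-methoxybenzyl]-3-[2,4-bis(benzyloxy)-3-methoxybenzyl]oxolan-2-one (C3 epimers) | COc1cc(C[C@H]2COC(=O)C2Cc2ccc(OCc3ccccc3)c(OC)c2OCc2ccccc2)ccc1OCc1ccccc1 | intermediate
23 | (3R,4R)-3-[2,4-bis(benzyloxy)-3-methoxybenzyl]-4-[4-(benzyloxy)-3-methoxybenzyl]oxolan-2-one | COc1cc(C[C@H]2COC(=O)[C@@H]2Cc2ccc(OCc3ccccc3)c(OC)c2OCc2ccccc2)ccc1OCc1ccccc1 | intermediate
24 | (3R,4R)-3-(2,4-dihydroxy-3-methoxybenzyl)-4-(4-hydroxy-3-methoxybenzyl)oxolan-2-one | COc1cc(C[C@H]2COC(=O)[C@@H]2Cc2ccc(O)c(OC)c2O)ccc1O | target

## Step count and least certain steps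

Total step count: 13. Longest linear sequence: 11 steps (steps 1, 2, 3 and 6 to 13, from 2-methoxyresorcinol); the ring B branch (steps 4 and 5) joins at step 6.

**Step 6 (key step).** Several processes may interfere:
- Proton transfer within or between molecules of 12 before it is captured by 11, since the CH2 between ring A and the lithiated alkene is acidic.
- Direct alkenyl transfer from boron to palladium (Suzuki–Miyaura path), or exchange of the acceptor and migrating roles of the two alkenyl groups.
- Weak facial discrimination by the ligand for this bulky migrating group.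
- 1,3-Boron shift or protodeboronation of the allylic boronate during reaction or purification.

Fallback, setting out from 6 and returning at 14: the C3–C4 bond and the C4 stereocentre would be made by lithiation–borylation, which needs neither 12 nor palladium in the stereo-defining event.
- Vinyl bromide 6 would be converted by Miyaura borylation (bis(pinacolato)diboron, PdCl2(PPh3)2, KOPh, toluene, 50 °C) into 2-{3-[2,4-bis(benzyloxy)-3-methoxyphenyl]prop-1-en-2-yl}-4,4,5,5-tetramethyl-1,3,2-dioxaborolane F1.
- Commercial homovanillyl alcohol F2 would be benzylated on the phenol (benzyl bromide, K2CO3, acetone) to 2-[4-(benzyloxy)-3-methoxyphenyl]ethan-1-ol F3 and carbamoylated (N,N-diisopropylcarbamoyl chloride, Et3N) to 2-[4-(benzyloxy)-3-methoxyphenyl]ethyl N,N-diisopropylcarbamate F4.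
- Deprotonation of F4 with s-BuLi and (−)-sparteine in Et2O at −78 °C should give the configurationally stable S lithiated carbamate F5. This adds to F1 with retention to give the boronate complex F6.
- On warming, the alkenyl group migrates from boron to carbon with inversion and expels the carbamate, which should give 14 with the R configuration.

**Step 3.** Magnesium insertion into the hindered, electron-rich bromide may be sluggish and accompanied by homocoupling, and the aryl metal may exchange with the vinylic bromide of the product. Fallback, setting out from 3 and returning at 6: bromine–lithium exchange (n-BuLi, THF, −78 °C), trapping with triisopropyl borate and acidic hydrolysis would give [2,4-bis(benzyloxy)-3-methoxyphenyl]boronic acid F7. An allyl–aryl Suzuki–Miyaura coupling of F7 with 4 (Pd(PPh3)4, K2CO3, THF/H2O) would then form the aryl–C7′ bond. It relies on the much faster oxidative addition of zerovalent palladium to the allylic than to the vinylic C–Br bond.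

**Step 10.** The silyl ether may be lost early in the medium, which becomes weakly acidic as acetic acid is released. Both primary carbons would then be oxidised and the regiochemistry of the lactone would be lost. The oxidation may also stall at the aldehyde. Fallback, setting out from 19 and returning at 22, without passing the acid:
- Oxidation with Dess–Martin periodinane (NaHCO3, CH2Cl2) would give (3R)-3-[4-(benzyloxy)-3-methoxybenzyl]-2-[2,4-bis(benzyloxy)-3-methoxybenzyl]-4-[(tert-butyldimethylsilyl)oxy]butanal F8.
- Buffered desilylation (TBAF, AcOH, THF) would let the freed C5 hydroxyl close onto the aldehyde to give the lactol (4R)-4-[4-(benzyloxy)-3-methoxybenzyl]-3-[2,4-bis(benzyloxy)-3-methoxybenzyl]oxolan-2-ol F9.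
- Oxidation of the lactol with Ag2CO3 on Celite in hot toluene (Fétizon oxidation) would give 22. Here C2 is raised to the acid level only after the ring has formed, so C5 cannot be over-oxidised.

## Further compounds

F1 | step 6 | 2-{3-[2,4-bis(benzyloxy)-3-methoxyphenyl]prop-1-en-2-yl}-4,4,5,5-tetramethyl-1,3,2-dioxaborolane | C=C(Cc1ccc(OCc2ccccc2)c(OC)c1OCc1ccccc1)B1OC(C)(C)C(C)(C)O1
F2 | step 6 | homovanillyl alcohol (4-(2-hydroxyethyl)-2-methoxyphenol) | COc1cc(CCO)ccc1O
F3 | step 6 | 2-[4-(benzyloxy)-3-methoxyphenyl]ethan-1-ol | COc1cc(CCO)ccc1OCc1ccccc1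
F4 | step 6 | 2-[4-(benzyloxy)-3-methoxyphenyl]ethyl N,N-diisopropylcarbamate | COc1cc(CCOC(=O)N(C(C)C)C(C)C)ccc1OCc1ccccc1
F5 | step 6 | (1S)-2-[4-(benzyloxy)-3-methoxyphenyl]-1-lithioethyl N,N-diisopropylcarbamate | COc1cc(C[C@H]([Li])OC(=O)N(C(C)C)C(C)C)ccc1OCc1ccccc1
F6 | step 6 | lithium {(1S)-2-[4-(benzyloxy)-3-methoxyphenyl]-1-[(diisopropylcarbamoyl)oxy]ethyl}{3-[2,4-bis(benzyloxy)-3-methoxyphenyl]prop-1-en-2-yl}(pinacolato)borate | COc1cc(C[C@H]([B-]2(OC(C)(C)C(C)(C)O2)C(=C)Cc2ccc(OCc3ccccc3)c(OC)c2OCc2ccccc2)OC(=O)N(C(C)C)C(C)C)ccc1OCc1ccccc1.[Li+]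
F7 | step 3 | [2,4-bis(benzyloxy)-3-methoxyphenyl]boronic acid | COc1c(OCc2ccccc2)ccc(B(O)O)c1OCc1ccccc1
F8 | step 10 | (3R)-3-[4-(benzyloxy)-3-methoxybenzyl]-2-[2,4-bis(benzyloxy)-3-methoxybenzyl]-4-[(tert-butyldimethylsilyl)oxy]butanal (C2 epimers) | O=CC(Cc1ccc(OCc2ccccc2)c(OC)c1OCc1ccccc1)[C@H](CO[Si](C)(C)C(C)(C)C)Cc1ccc(OCc2ccccc2)c(OC)c1
F9 | step 10 | (4R)-4-[4-(benzyloxy)-3-methoxybenzyl]-3-[2,4-bis(benzyloxy)-3-methoxybenzyl]oxolan-2-ol (epimers at C2 and C3) | COc1cc(C[C@H]2COC(O)C2Cc2ccc(OCc3ccccc3)c(OC)c2OCc2ccccc2)ccc1OCc1ccccc1
A1 | alternative 1 | (4R)-3-(hydroxymethylidene)-4-{[3-methoxy-4-(tosyloxy)phenyl]methyl}oxolan-2-one | COc1cc(C[C@H]2COC(=O)C2=CO)ccc1OS(=O)(=O)c1ccc(C)cc1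
A2 | alternative 1 | 2-methoxyresorcinol (identical with 1) | COc1c(O)cccc1O
A3 | alternative 1 | 7-hydroxy-3-[(2R)-1-hydroxy-3-(3-methoxy-4-tosyloxyphenyl)propan-2-yl]-8-methoxycoumarin | O=c1oc2c(OC)c(O)ccc2cc1[C@H](CO)Cc1ccc(OS(=O)(=O)c2ccc(C)cc2)c(OC)c1
A4 | alternative 2 | (2R,3E)-2-[4-(benzyloxy)-3-methoxybenzyl]-4-[2,4-bis(benzyloxy)-3-methoxyphenyl]but-3-en-1-ol | OC[C@H](Cc1ccc(OCc2ccccc2)c(OC)c1)/C=C/c1ccc(OCc2ccccc2)c(OC)c1OCc1ccccc1
A5 | alternative 2 | carbon dioxide | O=C=O
A6 | alternative 2 | (3R,4R)-3-[2,4-bis(benzyloxy)-3-methoxybenzyl]-4-[4-(benzyloxy)-3-methoxybenzyl]oxolan-2-one (identical with 23) | COc1cc(C[C@H]2COC(=O)[C@@H]2Cc2ccc(OCc3ccccc3)c(OC)c2OCc2ccccc2)ccc1OCc1ccccc1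
A7 | alternative 3 | dimethyl 2-{[(3R,4R)-4-[4-(benzyloxy)-3-methoxybenzyl]-2-oxooxolan-3-yl]methyl}propanedioate | COc1cc(C[C@H]2COC(=O)[C@@H]2CC(C(=O)OC)C(=O)OC)ccc1OCc1ccccc1
A8 | alternative 3 | 1-methoxybut-3-en-2-one | COCC(=O)C=C
A9 | alternative 3 | methyl 1-{[(3R,4R)-4-[4-(benzyloxy)-3-methoxybenzyl]-2-oxooxolan-3-yl]methyl}-3-methoxy-2,4-dioxocyclohexane-1-carboxylate (epimers at the cyclohexane carbons) | COc1cc(C[C@H]2COC(=O)[C@@H]2CC2(C(=O)OC)CCC(=O)C(OC)C2=O)ccc1OCc1ccccc1
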